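## Structural features

The target 23 is a 2,5-diaryl-3,4-dimethyltetrahydrofuran: one oxolane ring (O1, C2 to C5) with ring A (3,4-dimethoxyphenyl) on C2, methyl groups on C3 and C4, and ring B (4-hydroxy-3,5-dimethoxyphenyl) on C5. All four ring carbons are contiguous stereocentres, (2S,3S,4R,5R): the methyl groups are cis to each other, each aryl group is trans to its neighbouring methyl, and the two aryl groups are cis across O1. With two identical aryl groups this array would be meso, so the absolute configuration is decided only by which ring end carries ring A and which ring B. Fragile features are the two benzylic C–O bonds (C2–O1 and C5–O1) next to electron-rich arenes, which ionise under strong acid and can be hydrogenolysed, and the free, easily oxidised phenol of ring B. At the lactone and oxocarbenium stages the cis-dimethyl pair is also fragile, because it is the less stable arrangement next to an sp2 carbon. The real difficulty is the cis C3/C4 dimethyl unit flanked by two trans aryl groups, together with telling the two ends of the ring apart. The key step exploits the fact that C2–C3–C4–C5, with O1 on C2, is the chain from the α carbon to the side-chain carboxyl carbon of L-glutamic acid closed as a γ-lactone: C2 is the carbinol carbon whose one-carbon substituent shields one face, C3 is the β carbon and C4 the α carbon of the butenolide, and C5 is the lactone carbonyl.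

## Logic of the disconnections

23 to 22. Only the O–CH2Ph bond of the ring B ether is cut. The free phenol would not survive the organometallic, oxoammonium and photoredox steps, so it is unmasked last. The forward step must remove the benzyl group without hydrogenolysing C2–O1 or C5–O1.

22 to 20 and 21. The C2–aryl bond to ring A is cut. C2 carries the one-carbon placeholder inherited from the chiral pool, and a carboxyl group there can be exchanged for an aryl group through an α-oxy radical. This gives a commercial aryl bromide and a tetrahydrofuran-2-carboxylic acid whose C2 configuration no longer matters. The demand is that the planar radical is captured on the face opposite the C3 methyl.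

20 to 18 to 17. No skeletal bond is cut; the carboxyl is traced to the primary alcohol and then to its silyl ether. The oxidation must leave the benzylic ether at C5 and the aryl ethers alone, and any epimerisation at C2 in 19 or 20 is harmless.

17 to 12 and 14. The C5–aryl bond to ring B is cut, pairing a C5 oxocarbenium ion (from 12) with an arylzinc reagent (16, from 14). Putting hydrogen on C5 first and the aryl group second lets the aryl group enter anti to the two cis methyl groups, which is the trans relationship the target needs. The reverse order (aryl addition to the carbonyl of 10, then hydride delivery to the aryl-substituted oxocarbenium ion) was set aside. Hydride would be expected to enter anti to the methyls and leave ring B cis to them, and the conjugated cation would lose the C4 proton more easily. The forward step must ionise 12 without loss of the C4 configuration.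

12 to 11 to 10. The C5–S bond and the C5–H bond are traced back to the lactone carbonyl. This brings the problem to a γ-lactone in which C3 and C4 are already set. The reduction must stop at the lactol and must not enolise the α carbon.

10 to 8 (key step). The C3–CH3 bond and the C4–H bond (target numbering) are cut. This removes two stereocentres at once and leaves a flat butenolide with one stereocentre. The forward step needs methyl delivery anti to the C2 side chain and then protonation anti to the new methyl, without equilibration.

8 to 5 to 4. The ring C=C bond comes from a selenoxide elimination and the C4–CH3 bond from an enolate methylation. The elimination must go into the ring and not toward the methyl group, and the γ stereocentre must not be deprotonated.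

4 to 3 to 2 to 1. The Si–O bond, the reduction of the carboxyl to CH2OH, and the C2–O1 bond (formed with retention when the amino group is replaced) are undone in turn, reaching the amino acid. The deamination must proceed with net retention so that C2 keeps the S configuration.

14 to 13. The O–benzyl bond is cut to reach the commercial bromophenol; the bromine marks the ring B carbon that later bonds to C5.

## Other disconnections considered

Alternative 1: The cut is the C3–C4 bond together with the two C–H bonds that complete the methyl groups. This opens the ring to the bis-allylic, bis-benzylic ether A1, in which C2 and C5 each carry an aryl group and a vinyl group. In the forward step a manganese hydride (from a manganese diketonate, a silane and a peroxide) would transfer a hydrogen atom to one vinyl terminus. The secondary radical would close 5-exo onto the other vinyl group, and a second hydrogen atom would cap the primary radical, giving A2, the silyl ether of the target.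
- In its favour: it is very short and convergent, it makes the ring, the C3–C4 bond and both methyl groups in one operation, and it needs no placeholder carbon. The usual preferences of hexenyl radical closure (cis for a substituent on the radical carbon, trans to substituents on the flanking carbons) point qualitatively to the target's configuration.
- Against it here: A1 must be made as one diastereomer from two different secondary allylic benzylic alcohols, and etherification of such alcohols tends to scramble by ionisation or allylic transposition. The cis preference at C3/C4 is inherently modest. The doubly activated C–H bonds at C2 and C5 invite abstraction or alkene migration under hydride conditions.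
- Comparison: on step economy this plan is the better one. Structurally it presets C2 and C5 and lets them steer C3 and C4, the reverse of the chosen plan. Mechanistically it sets two centres in one weakly biased radical event, whereas the chosen plan sets each centre in a separate, strongly biased step.

Alternative 2: The cuts are C4–C5 and C2–C3, leading to the chiral arylacetamide A3 and cis-2-butene A4. In the forward step A3 would be activated with a sulfonic anhydride and a hindered pyridine base to a keteniminium ion, which adds across A4; hydrolysis gives the cyclobutanone A5. Regioselective Baeyer–Villiger oxygen insertion on the aryl-bearing side would give the lactone A6, and ring A would then be added at the derived lactol.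
- In its favour: the cis relationship of the methyl groups is taken directly from the alkene geometry, which is at least the equal of, and probably better than, a kinetic protonation. The aryl group settles trans to its neighbour by equilibration, and the sequence is shorter than the chosen one.
- Against it here: A4 is a gas that is needed in excess. The absolute configuration rests on an auxiliary whose induction with an unactivated internal alkene is uncertain. The electron-rich arene of A3 can compete for the anhydride or for the peracid, and the migrating-group preference in the oxygen insertion is expected but not assured.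
- Comparison: step economy and relative configuration at C3/C4 are points for this alternative. Absolute configuration is more secure in the chosen plan, where it comes from one chiral-pool centre. Both plans face the same final problem of adding an aryl group trans to a methyl at a lactol carbon.

Alternative 3: The cut is C2–C3, leading to veratryl alcohol A7 and isoprene A8. In the forward step a ruthenium hydride catalyst with a chiral diphosphine would dehydrogenate A7, hydrometalate A8 to a 1,2-dimethylallyl ruthenium species and add it to the resulting aldehyde. This gives the anti homoallylic alcohol A9, with ring A, the future O1, C2 and C3 in place. Hydroboration of the 1,1-disubstituted alkene, oxidation to the γ-lactone and installation of ring B would follow.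
- In its favour: it is redox-neutral, uses feedstocks, needs no placeholder carbon and no stoichiometric organometallic, and either enantiomer is available from the catalyst. On these points it is the better plan.
- Against it here: the key step does not touch C4. Regiochemistry of the isoprene hydrometalation and enantioselectivity for this exact pair would also have to be established.
- Comparison: this plan builds from the ring A end with catalyst control; the chosen plan builds from the middle with substrate control in a ring. Step economy is better up to A9 and about equal afterwards. The cis-dimethyl unit is the weak point here and the strong point of the chosen plan.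

Key step: step 6

Remark on the chemistry: the hydroxymethyl group is carried as its tert-butyldiphenylsilyl ether in place of a trityl ether, a change of protecting group only, because a trityl ether would be at risk under the sulfinic acid of step 8; the skeletons of 8 and 10 and the bonds made in step 6 are unchanged.

## Route

Step 1
Reactants: 1 L-glutamic acid
Product: 2 (S)-5-oxotetrahydrofuran-2-carboxylic acid
Conditions: NaNO2, aq. HCl, 0 °C to rt
Reagents that add atoms: none
Why: Nitrous acid deamination with participation of the neighbouring α-carboxylate, followed by lactonisation by the side-chain carboxyl, goes with net retention (double inversion), so the S centre of 1 is kept.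

Step 2
Reactants: 2 (S)-5-oxotetrahydrofuran-2-carboxylic acid
Product: 3 (S)-5-(hydroxymethyl)dihydrofuran-2(3H)-one
Conditions: BH3·SMe2, THF, 0 °C to rt; MeOH
Reagents that add atoms: none
Why: Borane reduces a carboxylic acid much faster than a lactone (chemoselective acid reduction), and the stereocentre is not involved.

Step 3
Reactants: 3 (S)-5-(hydroxymethyl)dihydrofuran-2(3H)-one
Product: 4 (S)-5-{[(tert-butyldiphenylsilyl)oxy]methyl}dihydrofuran-2(3H)-one
Conditions: t-BuPh2SiCl, imidazole, DMF, rt
Reagents that add atoms: tert-butyl(chloro)diphenylsilane, CC(C)(C)[Si](Cl)(c1ccccc1)c1ccccc1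
Why: Standard silylation of a primary alcohol; the bulky silyl ether later serves as the face-shielding group and withstands the base, hydride and mild acid steps that follow.

Step 4
Reactants: 4 (S)-5-{[(tert-butyldiphenylsilyl)oxy]methyl}dihydrofuran-2(3H)-one
Product: 5 (3R,5S)-5-{[(tert-butyldiphenylsilyl)oxy]methyl}-3-methyldihydrofuran-2(3H)-one (trans isomer drawn; any 3S epimer is carried along)
Conditions: LiN(i-Pr)2, THF, −78 °C; MeI, −78 to −40 °C
Reagents that add atoms: iodomethane, CI
Why: Lactone enolate alkylation; the electrophile enters mainly trans to the C5 side chain, and the new centre is of no consequence because step 5 makes it sp2.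

Step 5
Reactants: 5 (3R,5S)-5-{[(tert-butyldiphenylsilyl)oxy]methyl}-3-methyldihydrofuran-2(3H)-one
Product: 8 (S)-5-{[(tert-butyldiphenylsilyl)oxy]methyl}-3-methylfuran-2(5H)-one, via selenide 6 (not isolated), via selenoxide 7 (not isolated)
Conditions: LiN(i-Pr)2, THF, −78 °C; PhSeBr; then AcOH, 30% aq. H2O2, 0 °C to rt
Reagents that add atoms: benzeneselenenyl bromide, Br[Se]c1ccccc1 (selenium group carried only by 6 and 7); hydrogen peroxide, OO (oxygen carried only by 7)
Why: α-Selenenylation of the enolate, oxidation to the selenoxide and syn elimination below room temperature; elimination into the ring gives the conjugated endocyclic alkene, and the C5 stereocentre is not touched.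

Step 6
Reactants: 8 (S)-5-{[(tert-butyldiphenylsilyl)oxy]methyl}-3-methylfuran-2(5H)-one
Product: 10 (3R,4S,5S)-5-{[(tert-butyldiphenylsilyl)oxy]methyl}-3,4-dimethyldihydrofuran-2(3H)-one, via silyl ketene acetal 9 (not isolated)
Conditions: CuI, MeLi (gives Me2CuLi), Me3SiCl, THF, −78 °C; then t-BuCO2H, −78 to 0 °C; aq. NH4Cl
Reagents that add atoms: lithium dimethylcuprate, [Li+].C[Cu-]C (made in the flask from methyllithium, [Li]C, and CuI); chlorotrimethylsilane, C[Si](C)(C)Cl (silyl group carried only by 9)
Why: Lithium dimethylcuprate complexes the enone of 8 on the face away from the silyloxymethyl arm at C5, and transfer of methyl to the β carbon (C4 of the lactone, C3 of 23) with silylation of the carbonyl oxygen leaves silyl ketene acetal 9. The closest known reaction type is the chlorosilane-accelerated conjugate addition of an organocuprate to a γ-substituted butenolide; the silane is needed because the α-methyl group lowers the reactivity of the enone. No ring is closed; one skeletal bond (C–CH3) and one C–H bond are formed. The first new stereocentre is controlled by the C5 centre inherited from 1, whose bulky side chain blocks one face of the flat ring. When the hindered carboxylic acid is added, carbon protonation of 9 is irreversible and should occur on the face opposite the new β-methyl, the nearest substituent to the α carbon, which places the α-methyl cis to the β-methyl. The second stereocentre is therefore controlled by the first, so one chiral-pool centre is relayed to two. The step needs facial selectivity twice and no equilibration, since the cis-dimethyl lactone is the less stable epimer; the cold, weakly acidic quench and the absence of base are meant to secure this. Regioselectivity is not at issue because 1,4-addition is the only path open to the cuprate.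

Step 7
Reactants: 10 (3R,4S,5S)-5-{[(tert-butyldiphenylsilyl)oxy]methyl}-3,4-dimethyldihydrofuran-2(3H)-one
Product: 11 (3R,4S,5S)-5-{[(tert-butyldiphenylsilyl)oxy]methyl}-3,4-dimethyltetrahydrofuran-2-ol (both anomers)
Conditions: i-Bu2AlH, CH2Cl2, −78 °C; aq. potassium sodium tartrate
Reagents that add atoms: none
Why: Partial reduction of a γ-lactone stops at the aluminium hemiacetal at low temperature; the conditions are not basic, so the α-methyl centre should not epimerise.

Step 8
Reactants: 11 (3R,4S,5S)-5-{[(tert-butyldiphenylsilyl)oxy]methyl}-3,4-dimethyltetrahydrofuran-2-ol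
Product: 12 tert-butyl{[(2S,3S,4R)-3,4-dimethyl-5-(phenylsulfonyl)tetrahydrofuran-2-yl]methoxy}diphenylsilane (both C5 epimers)
Conditions: PhSO2H, CaCl2, CH2Cl2, 0 °C to rt
Reagents that add atoms: benzenesulfinic acid, OS(=O)c1ccccc1
Why: Acid-promoted exchange of the anomeric hydroxyl for sulfinate through the cyclic oxocarbenium ion gives the anomeric sulfone, a stable precursor of that cation; the silyl ether tolerates the weak acid and the anomeric configuration is irrelevant.

Step 9
Reactants: 13 4-bromo-2,6-dimethoxyphenol
Product: 14 2-(benzyloxy)-5-bromo-1,3-dimethoxybenzene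
Conditions: BnBr, K2CO3, DMF, rt
Reagents that add atoms: benzyl bromide, BrCc1ccccc1
Why: Williamson ether synthesis; the benzyl ether masks the acidic, oxidisable phenol for the organometallic, oxidation and photoredox steps.

Step 10
Reactants: 12 tert-butyl{[(2S,3S,4R)-3,4-dimethyl-5-(phenylsulfonyl)tetrahydrofuran-2-yl]methoxy}diphenylsilane; 14 2-(benzyloxy)-5-bromo-1,3-dimethoxybenzene
Product: 17 tert-butyl({(2S,3S,4R,5R)-5-[4-(benzyloxy)-3,5-dimethoxyphenyl]-3,4-dimethyltetrahydrofuran-2-yl}methoxy)diphenylsilane, via arylmagnesium bromide 15 (not isolated), via arylzinc bromide 16 (not isolated)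
Conditions: 14, Mg, THF, reflux; ZnBr2, THF, rt; then 12, THF, rt
Reagents that add atoms: magnesium, [Mg] (carried only by 15); zinc dibromide, Br[Zn]Br (zinc carried only by 16)
Why: Substitution of a 2-sulfonyl cyclic ether by an organozinc reagent: the zinc and magnesium halides ionise the sulfone to the five-membered oxocarbenium ion and 16 adds to it. Inside attack on the envelope that keeps the C3 methyl pseudoequatorial comes from the face opposite both cis methyl groups, so ring B should end up trans to the C4 methyl and cis to the C2 side chain, setting C5 as R.

Step 11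
Reactants: 17 tert-butyl({(2S,3S,4R,5R)-5-[4-(benzyloxy)-3,5-dimethoxyphenyl]-3,4-dimethyltetrahydrofuran-2-yl}methoxy)diphenylsilane
Product: 18 {(2S,3S,4R,5R)-5-[4-(benzyloxy)-3,5-dimethoxyphenyl]-3,4-dimethyltetrahydrofuran-2-yl}methanol
Conditions: Bu4NF, THF, 0 °C to rt
Reagents that add atoms: none
Why: Fluoride cleavage of the silyl ether; the benzyl ether, aryl ethers and ring are inert to fluoride.

Step 12
Reactants: 18 {(2S,3S,4R,5R)-5-[4-(benzyloxy)-3,5-dimethoxyphenyl]-3,4-dimethyltetrahydrofuran-2-yl}methanol
Product: 20 (2S,3S,4R,5R)-5-[4-(benzyloxy)-3,5-dimethoxyphenyl]-3,4-dimethyltetrahydrofuran-2-carboxylic acid, via aldehyde 19 (not isolated)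
Conditions: TEMPO (cat.), PhI(OAc)2, MeCN–H2O, rt
Reagents that add atoms: water, O
Why: Oxoammonium-mediated oxidation of the primary alcohol to aldehyde 19, whose hydrate is oxidised on to the acid in the aqueous medium; ethers are inert, and any epimerisation at C2 does not matter because step 13 erases that centre.

Step 13
Reactants: 20 (2S,3S,4R,5R)-5-[4-(benzyloxy)-3,5-dimethoxyphenyl]-3,4-dimethyltetrahydrofuran-2-carboxylic acid; 21 4-bromo-1,2-dimethoxybenzene
Product: 22 (2R,3R,4S,5S)-2-[4-(benzyloxy)-3,5-dimethoxyphenyl]-5-(3,4-dimethoxyphenyl)-3,4-dimethyltetrahydrofuran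
Conditions: NiCl2·glyme (cat.), 4,4'-di-tert-butyl-2,2'-bipyridine (cat.), Ir[dF(CF3)ppy]2(dtbbpy)PF6 (cat.), Cs2CO3, DMF, blue LEDs, rt
Reagents that add atoms: none
Why: Metallaphotoredox decarboxylative arylation of an α-oxy acid: the excited iridium photocatalyst oxidises the caesium carboxylate, loss of CO2 gives the C2 radical, the aryl nickel bromide complex formed from 21 and zerovalent nickel captures it, and reductive elimination from trivalent nickel forms the C2–aryl bond. The radical is planar, so the old C2 configuration is lost, and ring A should be delivered to the face opposite the adjacent C3 methyl (and the C4 methyl behind it), giving the 2,3-trans, 2,5-cis arrangement.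

Step 14
Reactants: 22 (2R,3R,4S,5S)-2-[4-(benzyloxy)-3,5-dimethoxyphenyl]-5-(3,4-dimethoxyphenyl)-3,4-dimethyltetrahydrofuran
Product: 23 4-[(2R,3R,4S,5S)-5-(3,4-dimethoxyphenyl)-3,4-dimethyltetrahydrofuran-2-yl]-2,6-dimethoxyphenol, the target (2S,3S,4R,5R)-2-(3,4-dimethoxyphenyl)-5-(4-hydroxy-3,5-dimethoxyphenyl)-3,4-dimethyltetrahydrofuran
Conditions: H2 (1 atm), Pd/C, EtOAc, rt
Reagents that add atoms: none
Why: Hydrogenolysis of the aryl benzyl ether; under neutral conditions at one atmosphere the ring benzylic C–O bonds should cleave much more slowly, so no stereocentre is touched.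

## Compound list

1 | L-glutamic acid, (S)-2-aminopentanedioic acid | N[C@@H](CCC(O)=O)C(O)=O | starting material
2 | (S)-5-oxotetrahydrofuran-2-carboxylic acid | O=C1CC[C@@H](C(=O)O)O1 | intermediate
3 | (S)-5-(hydroxymethyl)dihydrofuran-2(3H)-one | O=C1CC[C@@H](CO)O1 | intermediate
4 | (S)-5-{[(tert-butyldiphenylsilyl)oxy]methyl}dihydrofuran-2(3H)-one | CC(C)(C)[Si](c1ccccc1)(c1ccccc1)OC[C@H]2OC(=O)CC2 | intermediate
5 | (3R,5S)-5-{[(tert-butyldiphenylsilyl)oxy]methyl}-3-methyldihydrofuran-2(3H)-one (trans isomer drawn) | CC(C)(C)[Si](c1ccccc1)(c1ccccc1)OC[C@H]2OC(=O)[C@H](C)C2 | intermediate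
6 | (5S)-5-{[(tert-butyldiphenylsilyl)oxy]methyl}-3-methyl-3-(phenylselanyl)dihydrofuran-2(3H)-one (C3 epimers) | CC(C)(C)[Si](c1ccccc1)(c1ccccc1)OC[C@H]2OC(=O)C(C)([Se]c3ccccc3)C2 | intermediate
7 | (5S)-3-(benzeneseleninyl)-5-{[(tert-butyldiphenylsilyl)oxy]methyl}-3-methyldihydrofuran-2(3H)-one (mixture at C3 and Se) | CC(C)(C)[Si](c1ccccc1)(c1ccccc1)OC[C@H]2OC(=O)C(C)([Se](=O)c3ccccc3)C2 | intermediate
8 | (S)-5-{[(tert-butyldiphenylsilyl)oxy]methyl}-3-methylfuran-2(5H)-one | CC(C)(C)[Si](c1ccccc1)(c1ccccc1)OC[C@H]2OC(=O)C(C)=C2 | intermediate
9 | tert-butyl{[(2S,3S)-3,4-dimethyl-5-[(trimethylsilyl)oxy]-2,3-dihydrofuran-2-yl]methoxy}diphenylsilane | CC(C)(C)[Si](c1ccccc1)(c1ccccc1)OC[C@H]2OC(O[Si](C)(C)C)=C(C)[C@@H]2C | intermediate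
10 | (3R,4S,5S)-5-{[(tert-butyldiphenylsilyl)oxy]methyl}-3,4-dimethyldihydrofuran-2(3H)-one | CC(C)(C)[Si](c1ccccc1)(c1ccccc1)OC[C@H]2OC(=O)[C@H](C)[C@@H]2C | intermediate
11 | (3R,4S,5S)-5-{[(tert-butyldiphenylsilyl)oxy]methyl}-3,4-dimethyltetrahydrofuran-2-ol (both anomers) | CC(C)(C)[Si](c1ccccc1)(c1ccccc1)OC[C@H]2OC(O)[C@H](C)[C@@H]2C | intermediate
12 | tert-butyl{[(2S,3S,4R)-3,4-dimethyl-5-(phenylsulfonyl)tetrahydrofuran-2-yl]methoxy}diphenylsilane (both C5 epimers) | CC(C)(C)[Si](c1ccccc1)(c1ccccc1)OC[C@H]2OC(S(=O)(=O)c3ccccc3)[C@H](C)[C@@H]2C | intermediate
13 | 4-bromo-2,6-dimethoxyphenol | COc1cc(Br)cc(OC)c1O | starting material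
14 | 2-(benzyloxy)-5-bromo-1,3-dimethoxybenzene | COc1cc(Br)cc(OC)c1OCc1ccccc1 | intermediate
15 | [4-(benzyloxy)-3,5-dimethoxyphenyl]magnesium bromide | COc1cc([Mg]Br)cc(OC)c1OCc1ccccc1 | intermediate
16 | [4-(benzyloxy)-3,5-dimethoxyphenyl]zinc bromide | COc1cc([Zn]Br)cc(OC)c1OCc1ccccc1 | intermediate
17 | tert-butyl({(2S,3S,4R,5R)-5-[4-(benzyloxy)-3,5-dimethoxyphenyl]-3,4-dimethyltetrahydrofuran-2-yl}methoxy)diphenylsilane | CC(C)(C)[Si](c1ccccc1)(c1ccccc1)OC[C@H]2O[C@@H](c3cc(OC)c(OCc4ccccc4)c(OC)c3)[C@H](C)[C@@H]2C | intermediate
18 | {(2S,3S,4R,5R)-5-[4-(benzyloxy)-3,5-dimethoxyphenyl]-3,4-dimethyltetrahydrofuran-2-yl}methanol | OC[C@H]1O[C@@H](c2cc(OC)c(OCc3ccccc3)c(OC)c2)[C@H](C)[C@@H]1C | intermediate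
19 | (2S,3S,4R,5R)-5-[4-(benzyloxy)-3,5-dimethoxyphenyl]-3,4-dimethyltetrahydrofuran-2-carbaldehyde | O=C[C@H]1O[C@@H](c2cc(OC)c(OCc3ccccc3)c(OC)c2)[C@H](C)[C@@H]1C | intermediate
20 | (2S,3S,4R,5R)-5-[4-(benzyloxy)-3,5-dimethoxyphenyl]-3,4-dimethyltetrahydrofuran-2-carboxylic acid | OC(=O)[C@H]1O[C@@H](c2cc(OC)c(OCc3ccccc3)c(OC)c2)[C@H](C)[C@@H]1C | intermediate
21 | 4-bromo-1,2-dimethoxybenzene | COc1ccc(Br)cc1OC | starting material
22 | (2R,3R,4S,5S)-2-[4-(benzyloxy)-3,5-dimethoxyphenyl]-5-(3,4-dimethoxyphenyl)-3,4-dimethyltetrahydrofuran | COc1ccc([C@H]2O[C@@H](c3cc(OC)c(OCc4ccccc4)c(OC)c3)[C@H](C)[C@@H]2C)cc1OC | intermediate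
23 | 4-[(2R,3R,4S,5S)-5-(3,4-dimethoxyphenyl)-3,4-dimethyltetrahydrofuran-2-yl]-2,6-dimethoxyphenol | COc1ccc([C@H]2O[C@@H](c3cc(OC)c(O)c(OC)c3)[C@H](C)[C@@H]2C)cc1OC | target

## Step count and least certain steps

Total step count: 14. Longest linear sequence: 13 steps (steps 1 to 8 and 10 to 14, from 1 to 23); step 9 is a one-step side branch. Compounds 2 and 3 are also commercially available, which would let the sequence start up to two steps later.

Step 6 (key step). The most likely failure is incomplete facial discrimination in the carbon protonation of 9, or later equilibration at the α carbon; either erodes the cis relationship of the methyl groups. The conjugate addition may also be slow because the α-methyl group makes the β carbon less electrophilic. The fallback sets out from 4 and returns at 10: the methyl is added to the unmethylated ring and the α centre is set by hydrogenation instead of protonation. Compound 4 is dehydrogenated by the selenenylation and selenoxide elimination of step 5 to (S)-5-{[(tert-butyldiphenylsilyl)oxy]methyl}furan-2(5H)-one F1. Me2CuLi with Me3SiCl adds methyl anti to the side chain to give (4S,5S)-5-{[(tert-butyldiphenylsilyl)oxy]methyl}-4-methyldihydrofuran-2(3H)-one F2. Mannich-type α-methylenation (LiN(i-Pr)2, dimethylmethyleneiminium iodide, then MeI and mild base) gives (4S,5S)-5-{[(tert-butyldiphenylsilyl)oxy]methyl}-4-methyl-3-methylidenedihydrofuran-2(3H)-one F3. Hydrogenation of the exocyclic alkene over RhCl(PPh3)3 or Pd/C should add hydrogen to the face opposite the C4 methyl and give 10.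

Step 5. The selenoxide may eliminate toward the methyl group and give the exocyclic alkene, or enantiomeric purity may be lost by γ-deprotonation of the butenolide. The fallback sets out from 4 and returns at 8: the methyl group is put on by cross-coupling after the ring alkene is in place. Compound 4 is taken to (S)-5-{[(tert-butyldiphenylsilyl)oxy]methyl}furan-2(5H)-one F1 as above, where only ring hydrogens can be lost. Bromine addition and dehydrobromination with Et3N give (S)-3-bromo-5-{[(tert-butyldiphenylsilyl)oxy]methyl}furan-2(5H)-one F4, and a Stille methylation (Me4Sn, Pd(PPh3)4) gives 8.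

Step 10. The C4 configuration may be lost by reversible proton loss from the oxocarbenium ion, elimination to the enol ether may compete with substitution, or facial selectivity may be incomplete because the C2 side chain sits on the face that must be attacked. The fallback sets out from 11 and returns at 17: the C5–aryl bond is made by carbonyl addition and the ring is closed afterwards at the benzylic carbon. The aryllithium from 14 (n-BuLi, THF, −78 °C) adds to the open hydroxy-aldehyde form of 11 to give (1RS,2R,3S,4S)-1-[4-(benzyloxy)-3,5-dimethoxyphenyl]-5-[(tert-butyldiphenylsilyl)oxy]-2,3-dimethylpentane-1,4-diol F5. BF3·OEt2 in CH2Cl2 at low temperature ionises only the electron-rich benzylic alcohol. The remaining secondary hydroxyl closes the ring on the benzylic cation, with the aryl group expected trans to the neighbouring methyl, to give 17.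

Step 13. Oxidative addition of the electron-rich bromide 21 to nickel may be slow, so that protodecarboxylation of 20 competes, and facial selectivity in the capture of the C2 radical may be incomplete because ring B sits on the face that must be attacked. The fallback sets out from 20 and returns at 22: the radical exchange is replaced by a polar one. Oxidative decarboxylation of 20 with Pb(OAc)4 gives (3S,4R,5R)-5-[4-(benzyloxy)-3,5-dimethoxyphenyl]-3,4-dimethyltetrahydrofuran-2-yl acetate F6. A BF3·OEt2-promoted Friedel–Crafts reaction of its oxocarbenium ion with 1,2-dimethoxybenzene, which reacts para to a methoxy group, should place ring A anti to the C3 methyl and give 22.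

Further compounds

F1 | step 6 | (S)-5-{[(tert-butyldiphenylsilyl)oxy]methyl}furan-2(5H)-one | CC(C)(C)[Si](c1ccccc1)(c1ccccc1)OC[C@H]2OC(=O)C=C2
F2 | step 6 | (4S,5S)-5-{[(tert-butyldiphenylsilyl)oxy]methyl}-4-methyldihydrofuran-2(3H)-one | CC(C)(C)[Si](c1ccccc1)(c1ccccc1)OC[C@H]2OC(=O)C[C@@H]2C
F3 | step 6 | (4S,5S)-5-{[(tert-butyldiphenylsilyl)oxy]methyl}-4-methyl-3-methylidenedihydrofuran-2(3H)-one | CC(C)(C)[Si](c1ccccc1)(c1ccccc1)OC[C@H]2OC(=O)C(=C)[C@@H]2C
F4 | step 5 | (S)-3-bromo-5-{[(tert-butyldiphenylsilyl)oxy]methyl}furan-2(5H)-one | CC(C)(C)[Si](c1ccccc1)(c1ccccc1)OC[C@H]2OC(=O)C(Br)=C2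
F5 | step 10 | (1RS,2R,3S,4S)-1-[4-(benzyloxy)-3,5-dimethoxyphenyl]-5-[(tert-butyldiphenylsilyl)oxy]-2,3-dimethylpentane-1,4-diol | CC(C)(C)[Si](c1ccccc1)(c1ccccc1)OC[C@@H](O)[C@@H](C)[C@@H](C)C(O)c1cc(OC)c(OCc2ccccc2)c(OC)c1
F6 | step 13 | (3S,4R,5R)-5-[4-(benzyloxy)-3,5-dimethoxyphenyl]-3,4-dimethyltetrahydrofuran-2-yl acetate (C2 epimers) | CC(=O)OC1O[C@@H](c2cc(OC)c(OCc3ccccc3)c(OC)c2)[C@H](C)[C@@H]1C
A1 | alternative 1 | tert-butyl(4-{(1R)-1-[(1S)-1-(3,4-dimethoxyphenyl)prop-2-en-1-yl]oxyprop-2-en-1-yl}-2,6-dimethoxyphenoxy)dimethylsilane | COc1ccc([C@H](C=C)O[C@@H](c2cc(OC)c(O[Si](C)(C)C(C)(C)C)c(OC)c2)C=C)cc1OC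
A2 | alternative 1 | tert-butyl{4-[(2R,3R,4S,5S)-5-(3,4-dimethoxyphenyl)-3,4-dimethyltetrahydrofuran-2-yl]-2,6-dimethoxyphenoxy}dimethylsilane | COc1ccc([C@H]2O[C@@H](c3cc(OC)c(O[Si](C)(C)C(C)(C)C)c(OC)c3)[C@H](C)[C@@H]2C)cc1OC
A3 | alternative 2 | 2-[4-(benzyloxy)-3,5-dimethoxyphenyl]-1-[(2R,5R)-2,5-dimethylpyrrolidin-1-yl]ethan-1-one (auxiliary enantiomer drawn arbitrarily) | COc1cc(CC(=O)N2[C@H](C)CC[C@H]2C)cc(OC)c1OCc1ccccc1
A4 | alternative 2 | (Z)-but-2-ene | C/C=C\C
A5 | alternative 2 | (2R,3R,4S)-2-[4-(benzyloxy)-3,5-dimethoxyphenyl]-3,4-dimethylcyclobutan-1-one | O=C1[C@@H](c2cc(OC)c(OCc3ccccc3)c(OC)c2)[C@H](C)[C@@H]1C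
A6 | alternative 2 | (3S,4R,5R)-5-[4-(benzyloxy)-3,5-dimethoxyphenyl]-3,4-dimethyldihydrofuran-2(3H)-one | O=C1O[C@@H](c2cc(OC)c(OCc3ccccc3)c(OC)c2)[C@H](C)[C@@H]1C
A7 | alternative 3 | (3,4-dimethoxyphenyl)methanol | COc1ccc(CO)cc1OC
A8 | alternative 3 | 2-methylbuta-1,3-diene | C=CC(C)=C
A9 | alternative 3 | (1S,2S)-1-(3,4-dimethoxyphenyl)-2,3-dimethylbut-3-en-1-ol | COc1ccc(cc1OC)[C@@H](O)[C@@H](C)C(C)=C
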